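**Retrosynthetic overview**

1. Pyran locants used below: O1, C2 (carries the arylethyl chain), C4 (OH), C6 (aryl). The target comes from its bis-acetate, and that from a 2,6-cis-tetrahydropyran-4-one; the axial C4 alcohol is made last by equatorial hydride delivery.
2. The tetrahydropyran is the only ring to be built (both arenes are bought). It is formed in one catalytic enantioselective hetero-Diels–Alder event that makes O1–C2 and C5–C6: vanillin acetate supplies C6=O1, a 2-silyloxy-1,3-diene supplies C2–C3–C4–C5.
3. Enabling feature: ring oxygen O1 stands 1,3 to the C4 oxygen through C2–C3 and also through C6–C5. At the C4 ketone level O1=C6 is therefore an aryl aldehyde and C2=C3–C4(OSi)=C5 an oxygenated diene; the aryl acetate serves as electron-poor activating and protecting group.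
4. The diene comes from an E-enone (silyl triflate enolization), the enone from a Wittig reaction of a 3-arylpropanal, the aldehyde from hydrogenation of 4-acetoxy-3-methoxycinnamaldehyde.
5. Stereocontrol: C6 by the catalyst and C2 by the endo mode in the same event; C4 by substrate control in the next step.

Key step: step 4

Remark: both acetoxy aldehydes are taken as catalogue compounds (each is otherwise one acetylation from coniferyl aldehyde or vanillin), and the (1S,2R) catalyst antipode is assigned by analogy with the usual sense of induction of this catalyst family, to be confirmed in a pilot run.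

**Step 1**
Reactants: 1 (E)-3-(4-acetoxy-3-methoxyphenyl)prop-2-enal
Product: 2 3-(4-acetoxy-3-methoxyphenyl)propanal
Conditions: H2 (1 atm), 5% Pd/C, EtOAc, rt, stopped after 1 equiv H2
Reagents that add atoms: none
Why: Hydrogenation on palladium should saturate the conjugated C=C bond much faster than it reduces the aldehyde, and the aryl acetate is inert (chemoselective catalytic hydrogenation of an enal).

**Step 2**
Reactants: 2 3-(4-acetoxy-3-methoxyphenyl)propanal; 3 1-(triphenylphosphoranylidene)propan-2-one
Product: 4 (E)-6-(4-acetoxy-3-methoxyphenyl)hex-3-en-2-one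
Conditions: CH2Cl2, rt to 40 °C
Reagents that add atoms: none
Why: Wittig olefination with a stabilized acyl ylide should give the E-enone under neutral conditions that spare the enolizable aldehyde and the aryl acetate.

**Step 3**
Reactants: 4 (E)-6-(4-acetoxy-3-methoxyphenyl)hex-3-en-2-one
Product: 5 (E)-6-(4-acetoxy-3-methoxyphenyl)-2-(triethylsilyloxy)hexa-1,3-diene
Conditions: Et3SiOTf (1.1 equiv), Et3N (1.5 equiv), Et2O, –78 to 0 °C
Reagents that add atoms: triethylsilyl trifluoromethanesulfonate, CC[Si](CC)(CC)OS(=O)(=O)C(F)(F)F
Why: Soft enolization with a silyl triflate and a tertiary amine should silylate the ketone oxygen and remove a methyl proton, giving the cross-conjugated 2-silyloxy-1,3-diene with the E alkene untouched (silyl enol ether formation).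

**Step 4**
Reactants: 5 (E)-6-(4-acetoxy-3-methoxyphenyl)-2-(triethylsilyloxy)hexa-1,3-diene; 6 4-acetoxy-3-methoxybenzaldehyde (vanillin acetate)
Product: 8 (2S,6S)-2-[2-(4-acetoxy-3-methoxyphenyl)ethyl]-6-(4-acetoxy-3-methoxyphenyl)tetrahydro-4H-pyran-4-one, via cycloadduct silyl enol ether 7 (not isolated)
Conditions: CrCl(C27H29NO2) (10 mol %; trivalent chromium with the Schiff base dianion of (1S,2R)-1-aminoindan-2-ol and 3-(1-adamantyl)-2-hydroxy-5-methylbenzaldehyde), 4 Å molecular sieves, TBME, rt; then 0.5 M HCl, THF, 0 °C
Reagents that add atoms: none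
Why: The chromium Lewis acid binds the carbonyl oxygen of 6 and diene 5 adds in a concerted but asynchronous [4+2] cycloaddition, in which C5–C6 bond formation from the nucleophilic CH2 terminus leads and the ring is completed when the carbonyl oxygen bonds to the chain-bearing diene terminus (O1–C2); dilute acid then hydrolyses silyl enol ether 7 to ketone 8. The closest known reaction type is the enantioselective hetero-Diels–Alder reaction of 4-alkyl-2-silyloxy-1,3-dienes with aldehydes under tridentate Schiff-base chromium catalysis, in use for aliphatic, aromatic and heteroaromatic aldehydes. The tetrahydropyran, the only ring, is closed by intermolecular [4+2] cycloaddition, with both ring bonds O1–C2 and C5–C6 formed in this event. C6 (S) should be set by the catalyst, which leaves the Si face of the bound aldehyde open, and C2 (S) is set relative to C6 by the endo transition state acting on the E-configured diene, which places the two substituents cis. The step needs regio-, endo- and enantioface selectivity: the regiochemistry is secured by the polarity of the silyl enol ether, the cis relation by the fixed E geometry of 5, and the reactivity by the para-acetoxy group, which keeps the aryl aldehyde electrophilic and later holds back ionization of the benzylic C6–O1 bond.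

**Step 5**
Reactants: 8 (2S,6S)-2-[2-(4-acetoxy-3-methoxyphenyl)ethyl]-6-(4-acetoxy-3-methoxyphenyl)tetrahydro-4H-pyran-4-one
Product: 9 (2S,4S,6S)-2-[2-(4-acetoxy-3-methoxyphenyl)ethyl]-6-(4-acetoxy-3-methoxyphenyl)tetrahydro-2H-pyran-4-ol
Conditions: LiBH(s-Bu)3 (1.1 equiv), THF, –78 °C; then AcOH, –78 °C to rt
Reagents that add atoms: none
Why: In the chair with both C2 and C6 substituents equatorial the bulky tri-sec-butylborohydride should attack along the equatorial trajectory, so that the new C4 hydroxyl is axial and trans to both substituents (substrate-controlled ketone reduction), while at –78 °C the ketone reacts much faster than the aryl acetates.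

**Step 6**
Reactants: 9 (2S,4S,6S)-2-[2-(4-acetoxy-3-methoxyphenyl)ethyl]-6-(4-acetoxy-3-methoxyphenyl)tetrahydro-2H-pyran-4-ol
Product: 10 (2S,4S,6S)-2-[2-(4-hydroxy-3-methoxyphenyl)ethyl]-6-(4-hydroxy-3-methoxyphenyl)tetrahydro-2H-pyran-4-ol
Conditions: K2CO3 (0.3 equiv), MeOH, 0 °C to rt; pH 7 buffer work-up
Reagents that add atoms: none
Why: Base-catalysed methanolysis should cleave the two aryl acetates, the most reactive esters present, and with C4 at the alcohol level no stereocenter can epimerize by retro-oxa-Michael opening.

**Compound list**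

1 | (E)-3-(4-acetoxy-3-methoxyphenyl)prop-2-enal (4-acetoxy-3-methoxycinnamaldehyde) | CC(=O)Oc1ccc(/C=C/C=O)cc1OC | starting material
2 | 3-(4-acetoxy-3-methoxyphenyl)propanal | CC(=O)Oc1ccc(CCC=O)cc1OC | intermediate
3 | 1-(triphenylphosphoranylidene)propan-2-one | CC(=O)C=P(c1ccccc1)(c1ccccc1)c1ccccc1 | starting material
4 | (E)-6-(4-acetoxy-3-methoxyphenyl)hex-3-en-2-one | CC(=O)/C=C/CCc1ccc(OC(C)=O)c(OC)c1 | intermediate
5 | (E)-6-(4-acetoxy-3-methoxyphenyl)-2-(triethylsilyloxy)hexa-1,3-diene | C=C(O[Si](CC)(CC)CC)/C=C/CCc1ccc(OC(C)=O)c(OC)c1 | intermediate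
6 | 4-acetoxy-3-methoxybenzaldehyde (vanillin acetate) | CC(=O)Oc1ccc(C=O)cc1OC | starting material
7 | (2S,6S)-6-(4-acetoxy-3-methoxyphenyl)-2-[2-(4-acetoxy-3-methoxyphenyl)ethyl]-4-(triethylsilyloxy)-5,6-dihydro-2H-pyran | CC(=O)Oc1ccc(CC[C@H]2C=C(O[Si](CC)(CC)CC)C[C@@H](c3ccc(OC(C)=O)c(OC)c3)O2)cc1OC | intermediate
8 | (2S,6S)-2-[2-(4-acetoxy-3-methoxyphenyl)ethyl]-6-(4-acetoxy-3-methoxyphenyl)tetrahydro-4H-pyran-4-one | CC(=O)Oc1ccc(CC[C@H]2CC(=O)C[C@@H](c3ccc(OC(C)=O)c(OC)c3)O2)cc1OC | intermediate
9 | (2S,4S,6S)-2-[2-(4-acetoxy-3-methoxyphenyl)ethyl]-6-(4-acetoxy-3-methoxyphenyl)tetrahydro-2H-pyran-4-ol | CC(=O)Oc1ccc(CC[C@H]2C[C@H](O)C[C@@H](c3ccc(OC(C)=O)c(OC)c3)O2)cc1OC | intermediate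
10 | (2S,4S,6S)-2-[2-(4-hydroxy-3-methoxyphenyl)ethyl]-6-(4-hydroxy-3-methoxyphenyl)tetrahydro-2H-pyran-4-ol | COc1cc(CC[C@H]2C[C@H](O)C[C@@H](c3ccc(O)c(OC)c3)O2)ccc1O | target

**Step count and risks**

Total step count: 6. Longest linear sequence: 6 steps (1 → 2 → 4 → 5 → 8 → 9 → 10).

Steps most likely to fail:

Step 4. The cycloaddition of an aromatic aldehyde may be slow, and enantioface or endo control may erode. The fallback sets out from enone 4 and aldehyde 6 and replaces the cycloaddition by an aldol addition followed by ring closure. Enone 4 is converted with Ipc2BCl and Et3N (Et2O, –78 to 0 °C) into its dienyl diisopinocampheylborinate, using the Ipc2BCl enantiomer that directs the enolate to the Si face of the aldehyde. Addition to 6 at –78 °C and buffered H2O2 work-up should give the aldol adduct (1S,4E)-1,7-bis(4-acetoxy-3-methoxyphenyl)-1-hydroxyhept-4-en-3-one F1. A 6-endo-trig oxa-Michael addition under thermodynamic control (Amberlyst-15, CH2Cl2, rt) then forms the same O1–C2 bond with the 2,6-cis arrangement and comes back to the route at ketone 8.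

Step 5. Hydride delivery may show poor facial selectivity, or the hydride may attack the aryl acetates. The fallback sets out from ketone 8 and reaches the axial alcohol by inversion instead of by direct reduction. A small hydride (NaBH4, THF/EtOH, –20 °C) should attack axially and give the equatorial alcohol (2S,4R,6S)-2-[2-(4-acetoxy-3-methoxyphenyl)ethyl]-6-(4-acetoxy-3-methoxyphenyl)tetrahydro-2H-pyran-4-ol F2. Mitsunobu inversion (4-nitrobenzoic acid, PPh3, DIAD, THF, 0 °C to rt) should give the axial ester (2S,4S,6S)-2-[2-(4-acetoxy-3-methoxyphenyl)ethyl]-6-(4-acetoxy-3-methoxyphenyl)tetrahydro-2H-pyran-4-yl 4-nitrobenzoate F3. Methanolysis (K2CO3, MeOH) removes the nitrobenzoate together with both acetates and comes back to the route at target 10.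

Step 1. The aldehyde may be over-reduced or decarbonylated on palladium. The fallback sets out from enal 1 and uses organocatalytic transfer hydrogenation: diethyl 2,6-dimethyl-1,4-dihydropyridine-3,5-dicarboxylate as hydride donor, dibenzylammonium trifluoroacetate (cat.), THF, rt. Hydride is delivered only to the iminium-activated C=C bond, so the aldehyde oxidation level is never at risk. The fallback comes back to the route at aldehyde 2; no new compound is made (F0).

**Further compounds**

F1 | step 4 | (1S,4E)-1,7-bis(4-acetoxy-3-methoxyphenyl)-1-hydroxyhept-4-en-3-one | CC(=O)Oc1ccc(CC/C=C/C(=O)C[C@@H](c2ccc(OC(C)=O)c(OC)c2)O)cc1OC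
F2 | step 5 | (2S,4R,6S)-2-[2-(4-acetoxy-3-methoxyphenyl)ethyl]-6-(4-acetoxy-3-methoxyphenyl)tetrahydro-2H-pyran-4-ol | CC(=O)Oc1ccc(CC[C@H]2C[C@@H](O)C[C@@H](c3ccc(OC(C)=O)c(OC)c3)O2)cc1OC
F3 | step 5 | (2S,4S,6S)-2-[2-(4-acetoxy-3-methoxyphenyl)ethyl]-6-(4-acetoxy-3-methoxyphenyl)tetrahydro-2H-pyran-4-yl 4-nitrobenzoate | CC(=O)Oc1ccc(CC[C@H]2C[C@H](OC(=O)c4ccc(cc4)[N+](=O)[O-])C[C@@H](c3ccc(OC(C)=O)c(OC)c3)O2)cc1OC
F0 | step 1 | none | none
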